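Ring C of the flavone is opened at three bonds, C4a–C4, C4–C3 and O1–C2. Ring A then arrives as a mirror-symmetric 2-iodophloroglucinol derivative, C4 as carbon monoxide and C2–C3 as the ethynyl group on ring B. One palladium-catalysed carbonylative alkyne coupling with amine-mediated 6-endo closure builds ring C in a single flask. It exploits the equivalence of the two ring A oxygens flanking C4a, which become O1 and the hydrogen-bonded C5 hydroxyl. The alkyne partner already carries the complete erythro (αR,βS) aryl glycerol ether, with the benzylic oxygen as a triethylsilyl ether and the primary alcohol free for the later p-coumarate.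

Key step: step 10

Assumption: the chloroacetyl imide used in step 2 is a catalogue compound (otherwise one N-acylation of the parent oxazolidinone with chloroacetyl chloride); Cα, Cβ and Cγ denote the benzylic, aryloxy-bearing and primary carbons of the side chain.

Step 1
Reactants: 1 vanillin
Product: 2 3-methoxy-4-(triisopropylsilyloxy)benzaldehyde
Conditions: TIPSCl, imidazole, DMF, 0 °C → rt
Reagents that add atoms: triisopropylsilyl chloride, CC(C)[Si](Cl)(C(C)C)C(C)C
Why: Imidazole-promoted O-silylation of a phenol is routine, and the bulky aryl silyl ether masks the acidic hydroxyl through the amine-base aldol, hydride reduction, cross-coupling and carbonylation that follow.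

Step 2
Reactants: 3 4-bromo-2,6-dimethoxyphenol; 4 (S)-4-benzyl-3-(chloroacetyl)oxazolidin-2-one
Product: 5 (S)-4-benzyl-3-[(4-bromo-2,6-dimethoxyphenoxy)acetyl]oxazolidin-2-one
Conditions: K2CO3, NaI (10 mol %), acetone, rt → 40 °C
Reagents that add atoms: none
Why: Williamson ether synthesis in which the phenoxide displaces the halide of the strongly SN2-activated α-halo imide (iodide exchange in situ, Finkelstein) while the remote auxiliary stereocenter is untouched.

Step 3
Reactants: 5 (S)-4-benzyl-3-[(4-bromo-2,6-dimethoxyphenoxy)acetyl]oxazolidin-2-one; 2 3-methoxy-4-(triisopropylsilyloxy)benzaldehyde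
Product: 7 (S)-4-benzyl-3-{(2R,3R)-2-(4-bromo-2,6-dimethoxyphenoxy)-3-hydroxy-3-[3-methoxy-4-(triisopropylsilyloxy)phenyl]propanoyl}oxazolidin-2-one (anti aldol adduct), via trimethylsilyl ether 6 (not isolated)
Conditions: MgCl2 (20 mol %), Et3N, TMSCl, EtOAc, rt; then 1 M HCl, THF, 0 °C
Reagents that add atoms: none
Why: Evans magnesium halide-catalysed anti aldol, in which the magnesium-chelated Z enolate of the imide attacks the non-enolisable aryl aldehyde through a boat transition state on the face away from the benzyl group, so the auxiliary sets C2 (R, later Cβ) and the anti transition state sets C3 (R, later Cα), with silylation of the aldolate turning the catalyst over before mild acid frees the alcohol.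

Step 4
Reactants: 7 anti aldol adduct
Product: 8 (S)-4-benzyl-3-{(2R,3R)-2-(4-bromo-2,6-dimethoxyphenoxy)-3-[3-methoxy-4-(triisopropylsilyloxy)phenyl]-3-(triethylsilyloxy)propanoyl}oxazolidin-2-one
Conditions: TESOTf, 2,6-lutidine, CH2Cl2, −78 °C
Reagents that add atoms: triethylsilyl trifluoromethanesulfonate, CC[Si](CC)(CC)OS(=O)(=O)C(F)(F)F
Why: Silyl triflate silylation of a secondary aldol hydroxyl under a hindered base is standard, shuts off retro-aldol cleavage, and marks the benzylic oxygen so that only the primary one can be acylated later.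

Step 5
Reactants: 8 silylated aldol imide
Product: 9 (2S,3R)-2-(4-bromo-2,6-dimethoxyphenoxy)-3-[3-methoxy-4-(triisopropylsilyloxy)phenyl]-3-(triethylsilyloxy)propan-1-ol
Conditions: LiBH4, MeOH (1 equiv), THF, 0 °C
Reagents that add atoms: none
Why: Reductive cleavage of the N-acyloxazolidinone with lithium borohydride converts the exocyclic carbonyl into the primary alcohol without enolisation at the adjacent stereocenter and leaves the aryl bromide and both silyl ethers alone.

Step 6
Reactants: 9 bromoaryl ether alcohol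
Product: 10 (2S,3R)-2-{2,6-dimethoxy-4-[(trimethylsilyl)ethynyl]phenoxy}-3-[3-methoxy-4-(triisopropylsilyloxy)phenyl]-3-(triethylsilyloxy)propan-1-ol
Conditions: TMS-acetylene, PdCl2(PhCN)2 (3 mol %), [HP(t-Bu)3]BF4 (6 mol %), CuI (2 mol %), i-Pr2NH, dioxane, rt → 45 °C
Reagents that add atoms: ethynyltrimethylsilane, C#C[Si](C)(C)C
Why: Sonogashira coupling, for which the bulky electron-rich phosphine makes oxidative addition into the electron-rich but unhindered aryl bromide feasible near room temperature while the free alcohol and silyl ethers are indifferent to the amine base.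

Step 7
Reactants: 10 silylated alkyne
Product: 11 (2S,3R)-2-(4-ethynyl-2,6-dimethoxyphenoxy)-3-[3-methoxy-4-(triisopropylsilyloxy)phenyl]-3-(triethylsilyloxy)propan-1-ol
Conditions: K2CO3 (0.2 equiv), MeOH/THF, 0 °C
Reagents that add atoms: none
Why: Methoxide-catalysed protodesilylation cleaves the alkynyl C–Si bond within minutes at 0 °C, far faster than it attacks the hindered aryl triisopropylsilyl or secondary triethylsilyl ethers.

Step 8
Reactants: 12 phloroglucinol
Product: 13 5-(triisopropylsilyloxy)benzene-1,3-diol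
Conditions: 12 (3 equiv), TIPSCl (1 equiv), imidazole, DMF, 0 °C → rt
Reagents that add atoms: triisopropylsilyl chloride, CC(C)[Si](Cl)(C(C)C)C(C)C
Why: Statistical monosilylation of a threefold-symmetric triol cannot give regioisomers, and the excess of cheap triol (removed by aqueous wash) suppresses double silylation.

Step 9
Reactants: 13 5-(triisopropylsilyloxy)benzene-1,3-diol
Product: 15 2-iodo-5-(triisopropylsilyloxy)-1,3-phenylene diacetate, via iodoresorcinol 14 (not isolated)
Conditions: I2, NaHCO3, THF/H2O, 0 °C; then Ac2O, pyridine, DMAP (cat.), CH2Cl2, 0 °C → rt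
Reagents that add atoms: iodine, II; acetic anhydride, CC(=O)OC(C)=O
Why: Electrophilic aromatic iodination under bicarbonate buffering goes to the carbon flanked by the two free hydroxyls, as it does in resorcinol, and not next to the bulky silyl ether, and immediate acetylation turns the oxidation-prone iodoresorcinol into a storable diacetate that undergoes oxidative addition more readily.

Step 10
Reactants: 11 ring B alkyne; 15 2-iodo-5-(triisopropylsilyloxy)-1,3-phenylene diacetate; 16 carbon monoxide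
Product: 19 5-hydroxy-2-[4-({(2S,3R)-1-hydroxy-3-[3-methoxy-4-(triisopropylsilyloxy)phenyl]-3-(triethylsilyloxy)propan-2-yl}oxy)-3,5-dimethoxyphenyl]-7-(triisopropylsilyloxy)-4H-chromen-4-one, via ynone 17 (not isolated), via enaminone 18 (not isolated)
Conditions: CO (1 atm), PdCl2(PPh3)2 (5 mol %), dppp (5 mol %), thiourea (5 mol %), Et2NH (excess), DMF, 40 °C
Reagents that add atoms: none
Why: The aryl iodide adds oxidatively to zerovalent palladium, carbon monoxide inserts to give an aroylpalladium species, and coupling with the amine-deprotonated terminal alkyne releases ynone 17, forming C4a–C4 and C4–C3; diethylamine then adds to the ynone and removes both acetates by aminolysis to give enaminone 18, whose phenol attacks C2 and expels the amine, forming O1–C2. The closest known reaction type is the carbonylative Sonogashira annulation of ortho-iodophenols and their acetates with terminal alkynes to flavones. Ring C closes by a 6-endo addition–elimination at C2 of the enaminone, which rules out the 5-exo path to an aurone. No stereocenter is formed, and Cα and Cβ of the side chain carry no acidic hydrogen and are not at risk under the mild amine conditions. The step needs carbonylation to be faster than direct alkynylation, which the copper-free conditions under carbon monoxide provide, and it needs a single ring A regiochemistry, which the mirror symmetry of the iodoarene guarantees because either flanking oxygen gives the same ring while the other ends as the hydrogen-bonded C5 hydroxyl. The free primary alcohol, the triethylsilyl ether and both aryl triisopropylsilyl ethers should remain spectators, since an isolated alcohol is a far poorer partner for the aroylpalladium intermediate than the alkyne and hindered silyl ethers resist diethylamine at 40 °C.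

Step 11
Reactants: 20 p-coumaric acid
Product: 22 (E)-3-[4-(tert-butyldimethylsilyloxy)phenyl]prop-2-enoic acid, via silyl ester 21 (not isolated)
Conditions: TBSCl (2.3 equiv), imidazole, DMF, rt; then AcOH/THF/H2O, rt
Reagents that add atoms: tert-butyldimethylsilyl chloride, CC(C)(C)[Si](C)(C)Cl
Why: Exhaustive silylation followed by selective hydrolysis of the far more labile silyl ester is the usual way to mask only the phenol of a hydroxycinnamic acid, and the E alkene is not touched.

Step 12
Reactants: 19 flavone alcohol; 22 (E)-3-[4-(tert-butyldimethylsilyloxy)phenyl]prop-2-enoic acid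
Product: 23 (2S,3R)-2-{4-[5-hydroxy-4-oxo-7-(triisopropylsilyloxy)-4H-chromen-2-yl]-2,6-dimethoxyphenoxy}-3-[3-methoxy-4-(triisopropylsilyloxy)phenyl]-3-(triethylsilyloxy)propyl (E)-3-[4-(tert-butyldimethylsilyloxy)phenyl]prop-2-enoate
Conditions: 22 (1.2 equiv), EDC·HCl, DMAP (cat.), CH2Cl2, 0 °C → rt
Reagents that add atoms: none
Why: Steglich esterification, which acylates the primary alcohol because it is the only free aliphatic hydroxyl, the benzylic oxygen being silylated and the C5 phenol being held unreactive by its hydrogen bond to the C4 carbonyl.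

Step 13
Reactants: 23 fully silylated ester
Product: 24 (2S,3R)-2-[4-(5,7-dihydroxy-4-oxo-4H-chromen-2-yl)-2,6-dimethoxyphenoxy]-3-hydroxy-3-(4-hydroxy-3-methoxyphenyl)propyl (E)-3-(4-hydroxyphenyl)prop-2-enoate (CNP0264527.1)
Conditions: TBAF, AcOH (1:1, excess), THF, 0 °C → rt
Reagents that add atoms: none
Why: Fluoride-mediated cleavage of the three aryl silyl ethers and the triethylsilyl ether in one operation, buffered with acetic acid so that the cinnamate ester neither migrates to the liberated benzylic hydroxyl nor is cleaved and neither stereocenter is disturbed.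

Compound list

1 | vanillin | COc1cc(C=O)ccc1O | starting material
2 | 3-methoxy-4-(triisopropylsilyloxy)benzaldehyde | COc1cc(C=O)ccc1O[Si](C(C)C)(C(C)C)C(C)C | intermediate
3 | 4-bromo-2,6-dimethoxyphenol | COc1cc(Br)cc(OC)c1O | starting material
4 | (S)-4-benzyl-3-(chloroacetyl)oxazolidin-2-one | O=C1OC[C@H](Cc2ccccc2)N1C(=O)CCl | starting material
5 | (S)-4-benzyl-3-[(4-bromo-2,6-dimethoxyphenoxy)acetyl]oxazolidin-2-one | O=C1OC[C@H](Cc2ccccc2)N1C(=O)COc1c(OC)cc(Br)cc1OC | intermediate
6 | trimethylsilyl ether of anti aldol adduct 7 | COc1cc([C@@H](O[Si](C)(C)C)[C@H](C(=O)N2C(=O)OC[C@@H]2Cc2ccccc2)Oc2c(OC)cc(Br)cc2OC)ccc1O[Si](C(C)C)(C(C)C)C(C)C | intermediate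
7 | (S)-4-benzyl-3-{(2R,3R)-2-(4-bromo-2,6-dimethoxyphenoxy)-3-hydroxy-3-[3-methoxy-4-(triisopropylsilyloxy)phenyl]propanoyl}oxazolidin-2-one | COc1cc([C@@H](O)[C@H](C(=O)N2C(=O)OC[C@@H]2Cc2ccccc2)Oc2c(OC)cc(Br)cc2OC)ccc1O[Si](C(C)C)(C(C)C)C(C)C | intermediate
8 | (S)-4-benzyl-3-{(2R,3R)-2-(4-bromo-2,6-dimethoxyphenoxy)-3-[3-methoxy-4-(triisopropylsilyloxy)phenyl]-3-(triethylsilyloxy)propanoyl}oxazolidin-2-one | COc1cc([C@@H](O[Si](CC)(CC)CC)[C@H](C(=O)N2C(=O)OC[C@@H]2Cc2ccccc2)Oc2c(OC)cc(Br)cc2OC)ccc1O[Si](C(C)C)(C(C)C)C(C)C | intermediate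
9 | (2S,3R)-2-(4-bromo-2,6-dimethoxyphenoxy)-3-[3-methoxy-4-(triisopropylsilyloxy)phenyl]-3-(triethylsilyloxy)propan-1-ol | COc1cc([C@@H](O[Si](CC)(CC)CC)[C@H](CO)Oc2c(OC)cc(Br)cc2OC)ccc1O[Si](C(C)C)(C(C)C)C(C)C | intermediate
10 | (2S,3R)-2-{2,6-dimethoxy-4-[(trimethylsilyl)ethynyl]phenoxy}-3-[3-methoxy-4-(triisopropylsilyloxy)phenyl]-3-(triethylsilyloxy)propan-1-ol | COc1cc([C@@H](O[Si](CC)(CC)CC)[C@H](CO)Oc2c(OC)cc(C#C[Si](C)(C)C)cc2OC)ccc1O[Si](C(C)C)(C(C)C)C(C)C | intermediate
11 | (2S,3R)-2-(4-ethynyl-2,6-dimethoxyphenoxy)-3-[3-methoxy-4-(triisopropylsilyloxy)phenyl]-3-(triethylsilyloxy)propan-1-ol | COc1cc([C@@H](O[Si](CC)(CC)CC)[C@H](CO)Oc2c(OC)cc(C#C)cc2OC)ccc1O[Si](C(C)C)(C(C)C)C(C)C | intermediate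
12 | phloroglucinol | Oc1cc(O)cc(O)c1 | starting material
13 | 5-(triisopropylsilyloxy)benzene-1,3-diol | Oc1cc(O)cc(O[Si](C(C)C)(C(C)C)C(C)C)c1 | intermediate
14 | 2-iodo-5-(triisopropylsilyloxy)benzene-1,3-diol | Oc1cc(O[Si](C(C)C)(C(C)C)C(C)C)cc(O)c1I | intermediate
15 | 2-iodo-5-(triisopropylsilyloxy)-1,3-phenylene diacetate | CC(=O)Oc1cc(O[Si](C(C)C)(C(C)C)C(C)C)cc(OC(C)=O)c1I | intermediate
16 | carbon monoxide | [C-]#[O+] | starting material
17 | 2-{3-[ring B aryl]prop-2-ynoyl}-5-(triisopropylsilyloxy)-1,3-phenylene diacetate (ynone; ring B aryl as in 11) | COc1cc([C@@H](O[Si](CC)(CC)CC)[C@H](CO)Oc2c(OC)cc(C#CC(=O)c3c(OC(C)=O)cc(O[Si](C(C)C)(C(C)C)C(C)C)cc3OC(C)=O)cc2OC)ccc1O[Si](C(C)C)(C(C)C)C(C)C | intermediate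
18 | (E)-3-(diethylamino)-1-[2,6-dihydroxy-4-(triisopropylsilyloxy)phenyl]-3-[ring B aryl]prop-2-en-1-one (enaminone; ring B aryl as in 11) | COc1cc([C@@H](O[Si](CC)(CC)CC)[C@H](CO)Oc2c(OC)cc(/C(=C\C(=O)c3c(O)cc(O[Si](C(C)C)(C(C)C)C(C)C)cc3O)N(CC)CC)cc2OC)ccc1O[Si](C(C)C)(C(C)C)C(C)C | intermediate
19 | 5-hydroxy-2-[4-({(2S,3R)-1-hydroxy-3-[3-methoxy-4-(triisopropylsilyloxy)phenyl]-3-(triethylsilyloxy)propan-2-yl}oxy)-3,5-dimethoxyphenyl]-7-(triisopropylsilyloxy)-4H-chromen-4-one | COc1cc([C@@H](O[Si](CC)(CC)CC)[C@H](CO)Oc2c(OC)cc(-c3cc(=O)c4c(O)cc(O[Si](C(C)C)(C(C)C)C(C)C)cc4o3)cc2OC)ccc1O[Si](C(C)C)(C(C)C)C(C)C | intermediate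
20 | p-coumaric acid | O=C(O)/C=C/c1ccc(O)cc1 | starting material
21 | tert-butyldimethylsilyl (E)-3-[4-(tert-butyldimethylsilyloxy)phenyl]prop-2-enoate | CC(C)(C)[Si](C)(C)OC(=O)/C=C/c1ccc(O[Si](C)(C)C(C)(C)C)cc1 | intermediate
22 | (E)-3-[4-(tert-butyldimethylsilyloxy)phenyl]prop-2-enoic acid | O=C(O)/C=C/c1ccc(O[Si](C)(C)C(C)(C)C)cc1 | intermediate
23 | (2S,3R)-2-{4-[5-hydroxy-4-oxo-7-(triisopropylsilyloxy)-4H-chromen-2-yl]-2,6-dimethoxyphenoxy}-3-[3-methoxy-4-(triisopropylsilyloxy)phenyl]-3-(triethylsilyloxy)propyl (E)-3-[4-(tert-butyldimethylsilyloxy)phenyl]prop-2-enoate | COc1cc([C@@H](O[Si](CC)(CC)CC)[C@H](COC(=O)/C=C/c2ccc(O[Si](C)(C)C(C)(C)C)cc2)Oc2c(OC)cc(-c3cc(=O)c4c(O)cc(O[Si](C(C)C)(C(C)C)C(C)C)cc4o3)cc2OC)ccc1O[Si](C(C)C)(C(C)C)C(C)C | intermediate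
24 | (2S,3R)-2-[4-(5,7-dihydroxy-4-oxo-4H-chromen-2-yl)-2,6-dimethoxyphenoxy]-3-hydroxy-3-(4-hydroxy-3-methoxyphenyl)propyl (E)-3-(4-hydroxyphenyl)prop-2-enoate | COc1cc([C@@H](O)[C@H](COC(=O)/C=C/c2ccc(O)cc2)Oc2c(OC)cc(-c3cc(=O)c4c(O)cc(O)cc4o3)cc2OC)ccc1O | target

Total step count: 13. Longest linear sequence: 9 steps (steps 2, 3, 4, 5, 6, 7, 10, 12 and 13; the branch from vanillin through step 1 is equally long).

Steps most likely to fail

Step 10. Carbon monoxide insertion may lose out to direct alkynylation, the hindered aroylpalladium intermediate may be captured by the amine, or long exposure to diethylamine may strip the C7 silyl ether. The fallback brings C4 in already bound to ring A. Commercial 2,4,6-trihydroxybenzaldehyde is silylated at the non-chelated para hydroxyl (TIPSCl, imidazole) to give 2,6-dihydroxy-4-(triisopropylsilyloxy)benzaldehyde F1. Acetylation gives 2-formyl-5-(triisopropylsilyloxy)-1,3-phenylene diacetate F2. Pinnick oxidation (NaClO2, NaH2PO4, 2-methyl-2-butene) gives 2,6-diacetoxy-4-(triisopropylsilyloxy)benzoic acid F3, and oxalyl chloride with catalytic DMF gives 2,6-diacetoxy-4-(triisopropylsilyloxy)benzoyl chloride F4. Acyl Sonogashira coupling of F4 with alkyne 11 (PdCl2(PPh3)2, CuI, Et3N, THF, rt) should give ynone 17 as an isolated compound; the doubly ortho-substituted aroyl chloride should be slow to acylate the primary alcohol without a nucleophilic catalyst. Et2NH in DMF at 40 °C then closes ring C as in step 10. The fallback sets out from 11 and rejoins the route at 19 by way of 17.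

Step 3. The aryloxy oxygen may take part in chelation of the magnesium enolate and erode the anti preference or the facial bias. The fallback sets the two centres by a boron syn aldol and a separate inversion. Phenol 3 is alkylated with the enantiomeric, likewise purchasable (R)-chloroacetyl imide to give (R)-4-benzyl-3-[(4-bromo-2,6-dimethoxyphenoxy)acetyl]oxazolidin-2-one F5. Its dibutylboron enolate (Bu2BOTf, i-Pr2NEt, CH2Cl2, −78 → 0 °C) adds to aldehyde 2 through a Zimmerman–Traxler chair to give the Evans syn adduct F6, with Cβ correct and Cα epimeric. Mitsunobu reaction with 4-nitrobenzoic acid (PPh3, DIAD, THF, 0 °C) inverts the benzylic carbinol and gives the anti 4-nitrobenzoate F7. LiBH4 cleaves both the imide and the ester to the erythro diol F8. Double silylation (TESOTf, 2,6-lutidine) gives the bis(triethylsilyl) ether F9, and selective methanolysis of the primary silyl ether (PPTS, MeOH/CH2Cl2, 0 °C) returns alcohol 9. The fallback sets out from 3 and 2 and rejoins the route at 9.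

Step 9. Iodination may stray to the position beside the silyl ether or run on to double iodination. The fallback delivers iodine by directed ortho-metalation. Diol 13 is converted (MOMCl, i-Pr2NEt, CH2Cl2) into 1,3-bis(methoxymethoxy)-5-(triisopropylsilyloxy)benzene F10. Lithiation between the two acetal oxygens (n-BuLi, THF, 0 °C) and an I2 quench give 2-iodo-1,3-bis(methoxymethoxy)-5-(triisopropylsilyloxy)benzene F11. Brief acid methanolysis (cat. HCl, MeOH, 0 °C → rt) frees iodoresorcinol 14, which is acetylated as in the second stage of step 9. The fallback sets out from 13 and rejoins the route at 14, and from there at 15.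

Further compounds

F1 | step 10 | 2,6-dihydroxy-4-(triisopropylsilyloxy)benzaldehyde | O=Cc1c(O)cc(O[Si](C(C)C)(C(C)C)C(C)C)cc1O
F2 | step 10 | 2-formyl-5-(triisopropylsilyloxy)-1,3-phenylene diacetate | CC(=O)Oc1cc(O[Si](C(C)C)(C(C)C)C(C)C)cc(OC(C)=O)c1C=O
F3 | step 10 | 2,6-diacetoxy-4-(triisopropylsilyloxy)benzoic acid | CC(=O)Oc1cc(O[Si](C(C)C)(C(C)C)C(C)C)cc(OC(C)=O)c1C(=O)O
F4 | step 10 | 2,6-diacetoxy-4-(triisopropylsilyloxy)benzoyl chloride | CC(=O)Oc1cc(O[Si](C(C)C)(C(C)C)C(C)C)cc(OC(C)=O)c1C(=O)Cl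
F5 | step 3 | (R)-4-benzyl-3-[(4-bromo-2,6-dimethoxyphenoxy)acetyl]oxazolidin-2-one | O=C1OC[C@@H](Cc2ccccc2)N1C(=O)COc1c(OC)cc(Br)cc1OC
F6 | step 3 | (R)-4-benzyl-3-{(2R,3S)-2-(4-bromo-2,6-dimethoxyphenoxy)-3-hydroxy-3-[3-methoxy-4-(triisopropylsilyloxy)phenyl]propanoyl}oxazolidin-2-one | COc1cc([C@H](O)[C@H](C(=O)N2C(=O)OC[C@H]2Cc2ccccc2)Oc2c(OC)cc(Br)cc2OC)ccc1O[Si](C(C)C)(C(C)C)C(C)C
F7 | step 3 | (1R,2R)-3-[(R)-4-benzyl-2-oxooxazolidin-3-yl]-2-(4-bromo-2,6-dimethoxyphenoxy)-1-[3-methoxy-4-(triisopropylsilyloxy)phenyl]-3-oxopropyl 4-nitrobenzoate | COc1cc([C@@H](OC(=O)c2ccc(cc2)[N+](=O)[O-])[C@H](C(=O)N2C(=O)OC[C@H]2Cc2ccccc2)Oc2c(OC)cc(Br)cc2OC)ccc1O[Si](C(C)C)(C(C)C)C(C)C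
F8 | step 3 | (1R,2S)-2-(4-bromo-2,6-dimethoxyphenoxy)-1-[3-methoxy-4-(triisopropylsilyloxy)phenyl]propane-1,3-diol | COc1cc([C@@H](O)[C@H](CO)Oc2c(OC)cc(Br)cc2OC)ccc1O[Si](C(C)C)(C(C)C)C(C)C
F9 | step 3 | bis(triethylsilyl) ether of diol F8 | COc1cc([C@@H](O[Si](CC)(CC)CC)[C@H](CO[Si](CC)(CC)CC)Oc2c(OC)cc(Br)cc2OC)ccc1O[Si](C(C)C)(C(C)C)C(C)C
F10 | step 9 | 1,3-bis(methoxymethoxy)-5-(triisopropylsilyloxy)benzene | COCOc1cc(OCOC)cc(O[Si](C(C)C)(C(C)C)C(C)C)c1
F11 | step 9 | 2-iodo-1,3-bis(methoxymethoxy)-5-(triisopropylsilyloxy)benzene | COCOc1cc(O[Si](C(C)C)(C(C)C)C(C)C)cc(OCOC)c1I
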